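The leftover caught my eye first: at 90.0 min the cedar run still held 76.9 % of its starting material, the oak run 82.0 % and the elm run 87.8 %, so I stopped thinking in percentages and asked for the rate itself.

common to all: gas phase 26 mM (held)

| charge | starting material | catalyst | remark | time |
|---|---|---|---|---|
| oak | 1.1 M | 0.2 mol% | run made earlier |  |
| elm | 1.8 M | 0.2 mol% | run made earlier |  |
| cedar | 0.80 M | 0.1 mol% | run made earlier |  |
| flask | 0.80 M | 0.2 mol% |  | 1.5 h |

| run | time / min | product / % | starting material / % |
|---|---|---|---|
| oak | 8.00 | 0.9 | 98.7 |
| oak | 12.0 | 2.4 | 97.9 |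
| oak | 20.0 | 4.7 | 96.9 |
| oak | 30.0 | 6.4 | 93.6 |
| oak | 50.0 | 10.2 | 89.8 |
| oak | 90.0 | 17.6 | 82.0 |
| elm | 6.00 | 0.7 | 99.2 |
| elm | 20.0 | 2.5 | 97.7 |
| elm | 30.0 | 4.2 | 97.0 |
| elm | 50.0 | 6.3 | 93.6 |
| elm | 60.0 | 7.3 | 93.1 |
| elm | 90.0 | 10.5 | 87.8 |
| cedar | 8.00 | 1.9 | 98.1 |
| cedar | 25.0 | 6.6 | 93.6 |
| cedar | 40.0 | 10.4 | 90.1 |
| cedar | 60.0 | 15.5 | 84.4 |
| cedar | 90.0 | 23.8 | 76.9 |

(readings scatter by 0.5 percentage points)

- at the start none of the gas phase is in solution

- violet: doubling the saturation concentration of gas phase, all else as stated
- red: doubling the amount of catalyst, all else as stated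
- grey: doubling the transfer coefficient of the gas phase, all else as stated

- product at 1.5 h, in percent of the starting material charged
- concentration of dissolved gas in solution at 25 min, in percent of saturation
- the change that raises the amount of product at 1.5 h, in percent of the starting material charged most ("none" if none brings more than 2 percentage points) (violet / red / grey / none)
- amount of product at 1.5 h, in percent of the starting material charged, after red

Cedar's last product reading makes 2.12 mM min⁻¹, and this I called the delivery rate D, the concentration of product made per minute up to that reading; oak gives 2.15 mM min⁻¹ and elm 2.10 mM min⁻¹, although elm began with 1.8 M of starting material and cedar with 0.80 M. Then I looked for what slows it. Between its first and last readings cedar's starting material shrank by a factor of 0.784, yet its last stretch ran at 2.21 mM min⁻¹, not slower than the 2.11 mM min⁻¹ up to 25.0 min. Oak, with twice cedar's loading of catalyst and with 1.1 M against 0.80 M of starting material, delivered 1.02 times D. With neither factor showing in the readings, I saw no accumulated slowing to subtract, and D over 1.5 h on 0.80 M gave me 23.9 % for the flask.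

The forecast said 23.8 %, 2 % of saturation at 25 min, violet as the best change and 24 % after red: "So gas transfer limits the reaction".

The flask gave 24.0 %, 2.46 % of saturation at 25 min, and violet as the best change with a gain of 24 percentage points, against 22 points for grey; red gave 24.3 %.

    gas phase ⇌ dissolved gas, rate k1*(csat - [dissolved gas]) (kL = 5.10 h⁻¹)
    starting material + dissolved gas + catalyst ⇌ catalyst + product (K = 770 M⁻¹, k = 2.00 × 10⁵ M⁻² h⁻¹)
    dissolved gas + catalyst ⇌ idle complex, settled at all times (K = 16.0 M⁻¹)

Part of why the flask stood at 24.0 % is the slow crossing of the gas, together with the reading at 1.5 h and not ten times later: taking away either gives 95.2 %. What would undo such a number shows in the neighbour flask with 0.32 M of starting material, where D predicts 59.6 % but that neighbour holds 49.7 % of product, an average delivery of 1.77 mM min⁻¹, less than D. The neighbour's dissolved gas, higher than in the asked flask, had reached 24.7 % of saturation at 1.50 h.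

The numbers in the tables were generated by integration for substances that don't exist; noise was put on by code.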